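Count the chains first. Z turns into L, L and Q start a living end D, D adds Q to make E, and D can also pass with Q into G. The average asked for is E divided by the chains begun, living or dead.

all flasks: Q 0.20 M
- midnight: Z 1.5 mol%; run made earlier
- noon: Z 5.9 mol%; run made earlier
- theta: Z 1 mol%; time 12 min
- beta: Z 4 mol%; time 12 min

| run | time / min | E / % |
|---|---|---|
| midnight | 0.500 | 3 |
| midnight | 0.833 | 4 |
| midnight | 1.50 | 9 |
| midnight | 3.00 | 32 |
| midnight | 6.00 | 64 |
| noon | 1.33 | 30 |
| noon | 2.50 | 66 |
| noon | 4.00 | 93 |
| noon | 5.00 | 97 |
| noon | 6.00 | 99 |

(readings scatter by 1.5 percentage points)

- the average divides the monomer in chains by the number of chains begun, living and dead together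
- steps thought possible: Q + L -> D + E; Q + D -> E + D; Z -> L; D + Q -> G
- the earlier runs do not show the number of chains; that part of a forecast is a guess

- which of the two ends with the longer chains by the average number of monomer units in a chain (chains begun, living or dead) ("neither" if they lie within 10%) (theta / beta / neither)
- average number of monomer units in a chain (chains begun, living or dead) at the end, theta
- average number of monomer units in a chain (chains begun, living or dead) at the end, beta

Each chain begun takes one Z, so the chains cannot outnumber the Z charged. My rule of thumb is therefore E divided by Z charged, a floor on the average for a given E. At full conversion it gives 100 units in theta and 25.0 in beta.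

Next I need how far E gets. After a lag, −ln(1−E) climbs along a line, so the loss of [Q] looks pseudo-first-order. I read a time constant of 4.72 min from the midnight run and 0.949 min from the noon run, and the line from midnight meets zero at a lag of 1.18 min. Scaling each inversely with the Z loading, from the nearer run, gives 7.08 min for theta and 1.40 min for beta. By this reckoning theta reaches 78.3% in 12 min, so the rule gives it a floor of 78.3.

The rule has a border, since L needs Q to start a chain. For theta, the time constant of the loss of Q divided by the lag is 5.99, and this ratio I call the race number. For beta it is 1.19, smaller, so in beta I expect Q to be lost on about the timescale of the lag. The lag marks the first sign of Z, and the runs do not show chains, so it is a guess that some Z in beta comes too late. I put beta above 25.0 but below the 78.3 of theta, so I expect theta to have the longer chains.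

The forecast names theta, with 80 and 25.5, holding that “Every Z should then begin a chain”, so for beta it stays close to my floor where I expect more.

Theta, at race number 5.99, gives 83.1 with E at 76.8%. Beta, at 1.19, gives 34.9, above the floor, with Q down to 0.0100% while [L] stands at 0.00177 M and Z at 6.97% of its charge.

    Q + L → D + E (k = 1.03 /M/s)
    Q + D → E + D, rate k2*[D]*[Q] (k = 3.77 /M/s)
    Z → L (k = 0.00370 /s)
    D + Q → G (k = 0.0324 /M/s)

A neighbouring flask is like theta but charged with 0.25 mol% of Z, and its race number is 24.0. Its E of 24.0% over the Z charged gives a floor of 95.9. That neighbouring flask gives 103, with 6.97% of its Z still unspent at 12.0 min.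

The numbers in the tables are simulated with constants of no real substance; the scatter is artificial.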